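## Retrosynthetic overview

1. The bridging C–aryl bond to ring A is cut last: a Friedel–Crafts-type Michael addition of the prenylated (R)-2-methylbutanoylphloroglucinol 21 to the quinone methide 24 of ring B, under a chiral squaramide, sets the bridge stereocentre.
2. The bench-stable precursor of quinone methide 24 is the sulfone 23, made from prenylated isobutyrylphloroglucinol 10, 6-methylheptanal 5 and p-toluenesulfinic acid (aldol-type hydroxyalkylation to carbinol 22, then acid-promoted replacement of the benzylic hydroxyl by sulfinate).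
3. 10 and 21 both come from phloroglucinol by Friedel–Crafts acylation and mono-C-prenylation; the (R)-2-methylbutanoyl unit comes from an Evans methylation.
4. Aldehyde 5 comes from a 3-methylbutyl Grignard reagent and a bromoacetal.
5. No ring is built: both benzene rings are bought as phloroglucinol. Ring B is elaborated first as the electrophile, and ring A is joined last.

Assumption: the target is read as (R) at the bridging methine and (R) at C-2 of the 2-methylbutanoyl group. The squaramide in step 12 is defined as the pseudoenantiomer, quinidine- or quinine-derived, that favours this bridge epimer.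

## Route

Step 1
Reactants: 1 1-bromo-3-methylbutane; 2 2-(2-bromoethyl)-1,3-dioxolane
Product: 4 2-(5-methylhexyl)-1,3-dioxolane, via 3-methylbutylmagnesium bromide 3 (not isolated)
Conditions: Mg, THF, 40 °C; then 2, Li2CuCl4 (3 mol %), THF, −10 °C → rt
Reagents that add atoms: none
Why: A copper-catalysed Grignard cross-coupling (Kochi coupling) joins two unhindered primary sp3 carbons cleanly, and the dioxolane keeps the aldehyde carbon inert to the Grignard reagent.

Step 2
Reactants: 4 2-(5-methylhexyl)-1,3-dioxolane
Product: 5 6-methylheptanal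
Conditions: 1 M HCl, THF, rt
Reagents that add atoms: water, O
Why: Acid-catalysed acetal hydrolysis is driven to completion by excess water and touches nothing else in this saturated chain.

Step 3
Reactants: 6 phloroglucinol (benzene-1,3,5-triol); 7 2-methylpropanoyl chloride
Product: 8 2-methyl-1-(2,4,6-trihydroxyphenyl)propan-1-one
Conditions: AlCl3 (4 equiv), PhNO2/CH2Cl2, rt → 40 °C; then ice/1 M HCl
Reagents that add atoms: none
Why: Friedel–Crafts acylation of the very electron-rich triol stops at the monoketone because the acylated ring is deactivated and held as an aluminium chelate.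

Step 4
Reactants: 8 2-methyl-1-(2,4,6-trihydroxyphenyl)propan-1-one; 9 1-bromo-3-methylbut-2-ene (prenyl bromide)
Product: 10 2-methyl-1-[2,4,6-trihydroxy-3-(3-methylbut-2-enyl)phenyl]propan-1-one
Conditions: 9 (1.0 equiv), 10% aq. KOH, 0 °C, 1 h; then 1 M HCl; silica chromatography
Reagents that add atoms: none
Why: C-alkylation of the ambident phloroglucinolate (SN2 allylation of a vinylogous enolate) is favoured over O-alkylation in water, the two free ring positions of 8 are equivalent, and one equivalent of bromide at 0 °C holds the reaction largely at the mono-prenyl stage, with over-alkylated material and recovered 8 separated on silica.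

Step 5
Reactants: 11 (R)-4-benzyl-1,3-oxazolidin-2-one; 12 butanoyl chloride
Product: 14 (R)-4-benzyl-3-butanoyl-1,3-oxazolidin-2-one, via lithiated oxazolidinone 13 (not isolated)
Conditions: n-BuLi, THF, −78 °C; then 12, −78 → 0 °C
Reagents that add atoms: none
Why: N-acylation of the lithium amide of the oxazolidinone with an acid chloride is near-quantitative and installs the chiral imide.

Step 6
Reactants: 14 (R)-4-benzyl-3-butanoyl-1,3-oxazolidin-2-one
Product: 16 (R)-4-benzyl-3-[(R)-2-methylbutanoyl]-1,3-oxazolidin-2-one, via sodium Z-enolate 15 (not isolated)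
Conditions: NaN(SiMe3)2, THF, −78 °C; then MeI, −78 °C; chromatography and recrystallisation to one diastereomer
Reagents that add atoms: iodomethane, CI
Why: Evans asymmetric alkylation: the chelated Z-enolate is methylated on the face away from the benzyl group, which with the (R)-auxiliary gives the (R)-2-methylbutanoyl centre (about 10:1), and the minor diastereomer is removed by chromatography and crystallisation.

Step 7
Reactants: 16 (R)-4-benzyl-3-[(R)-2-methylbutanoyl]-1,3-oxazolidin-2-one
Product: 18 (R)-2-methylbutanoic acid, via (R)-2-methylbutaneperoxoic acid 17 (not isolated)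
Conditions: LiOH, H2O2, THF/H2O (3:1), 0 °C; then aq. Na2SO3; then 1 M HCl
Reagents that add atoms: hydrogen peroxide, OO
Why: Hydroperoxide attacks the exocyclic imide carbonyl selectively (nucleophilic acyl substitution) without enolisation, so the acid is released with its stereocentre intact and the auxiliary is recovered.

Step 8
Reactants: 18 (R)-2-methylbutanoic acid
Product: 19 (R)-2-methylbutanoyl chloride
Conditions: (COCl)2, DMF (cat.), CH2Cl2, 0 °C → rt; short-path distillation
Reagents that add atoms: oxalyl chloride, ClC(=O)C(Cl)=O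
Why: Acid chloride formation through the Vilsmeier-type chloroiminium ion runs at room temperature without base, so no ketene can form and the α-stereocentre is kept.

Step 9
Reactants: 6 phloroglucinol; 19 (R)-2-methylbutanoyl chloride
Product: 20 (R)-2-methyl-1-(2,4,6-trihydroxyphenyl)butan-1-one
Conditions: AlCl3 (4 equiv), PhNO2/CH2Cl2, 0 °C → rt; then ice/1 M HCl
Reagents that add atoms: none
Why: Friedel–Crafts acylation as in step 3, run base-free at or below room temperature so that the α-stereocentre is not enolised (the ee of 20 is checked by chiral HPLC).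

Step 10
Reactants: 20 (R)-2-methyl-1-(2,4,6-trihydroxyphenyl)butan-1-one; 9 1-bromo-3-methylbut-2-ene
Product: 21 (R)-2-methyl-1-[2,4,6-trihydroxy-3-(3-methylbut-2-enyl)phenyl]butan-1-one
Conditions: 9 (1.0 equiv), 10% aq. KOH, 0 °C, 1 h; then 1 M HCl; silica chromatography
Reagents that add atoms: none
Why: The same C-prenylation (SN2 allylation of the phloroglucinolate) as in step 4; the aryl ketone sits as a phenoxide polyanion in cold aqueous KOH and is not enolised, so the (R)-centre survives.

Step 11
Reactants: 10 2-methyl-1-[2,4,6-trihydroxy-3-(3-methylbut-2-enyl)phenyl]propan-1-one; 5 6-methylheptanal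
Product: 23 2-methyl-1-[2,4,6-trihydroxy-3-(3-methylbut-2-enyl)-5-[6-methyl-1-(4-methylphenyl)sulfonylheptyl]phenyl]propan-1-one (racemic at the sulfonyl-bearing carbon), via benzylic carbinol 22 (not isolated)
Conditions: 5 (1.5 equiv), p-TolSO2H (3 equiv), EtOH/H2O (2:1), rt, 10 added slowly; product filtered off
Reagents that add atoms: 4-methylbenzenesulfinic acid, Cc1ccc(cc1)S(=O)O
Why: Aldol-type hydroxyalkylation of the aldehyde by the only free ring carbon of 10 gives carbinol 22, whose benzylic hydroxyl ionises in the acidic medium to a cation stabilised by three ring oxygens that the excess sulfinate captures at sulfur (SN1 substitution) faster than a second molecule of 10 can add, leaving the electrophile as a crystalline sulfone.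

Step 12
Reactants: 23 the sulfone from step 11; 21 (R)-2-methyl-1-[2,4,6-trihydroxy-3-(3-methylbut-2-enyl)phenyl]butan-1-one
Product: 25 (2R)-2-methyl-1-[2,4,6-trihydroxy-3-(3-methylbut-2-enyl)-5-[(1R)-6-methyl-1-[2,4,6-trihydroxy-3-(3-methylbut-2-enyl)-5-(2-methylpropanoyl)phenyl]heptyl]phenyl]butan-1-one (CNP0279787.1), via quinone methide 24 (not isolated)
Conditions: N-[3,5-bis(trifluoromethyl)phenyl]squaramide of 9-amino-9-deoxyepiquinidine or 9-amino-9-deoxyepiquinine (10 mol %, used as whichever pseudoenantiomer delivers the (R)-bridge centre), 5% aq. NaHCO3, CHCl3, 0 °C; then cold 0.5 M HCl wash; preparative HPLC to remove the minor bridge epimer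
Reagents that add atoms: none
Why: Base-induced loss of sulfinate from the phenoxide of 23 (E1cB) releases quinone methide 24 at low concentration, and the only free ring carbon of 21 adds to it in a Friedel–Crafts-type Michael addition inside the chiral ion pair (squaramide N–H bonds on the methide carbonyl, quinuclidinium on the phloroglucinolate), which fixes the attacked face and so the (R)-bridge centre; both rings are then fully substituted, so no further alkylation can occur.

## Compound list

1 | 1-bromo-3-methylbutane | CC(C)CCBr | starting material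
2 | 2-(2-bromoethyl)-1,3-dioxolane | BrCCC1OCCO1 | starting material
3 | 3-methylbutylmagnesium bromide (not isolated) | CC(C)CC[Mg]Br | intermediate
4 | 2-(5-methylhexyl)-1,3-dioxolane | CC(C)CCCCC1OCCO1 | intermediate
5 | 6-methylheptanal | CC(C)CCCCC=O | intermediate
6 | phloroglucinol (benzene-1,3,5-triol) | Oc1cc(O)cc(O)c1 | starting material
7 | 2-methylpropanoyl chloride | CC(C)C(Cl)=O | starting material
8 | 2-methyl-1-(2,4,6-trihydroxyphenyl)propan-1-one | CC(C)C(=O)c1c(O)cc(O)cc1O | intermediate
9 | 1-bromo-3-methylbut-2-ene (prenyl bromide) | CC(C)=CCBr | starting material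
10 | 2-methyl-1-[2,4,6-trihydroxy-3-(3-methylbut-2-enyl)phenyl]propan-1-one | CC(C)C(=O)c1c(O)cc(O)c(CC=C(C)C)c1O | intermediate
11 | (R)-4-benzyl-1,3-oxazolidin-2-one | O=C1N[C@H](Cc2ccccc2)CO1 | starting material
12 | butanoyl chloride | CCCC(Cl)=O | starting material
13 | N-lithio-(R)-4-benzyl-1,3-oxazolidin-2-one (not isolated) | [Li]N1[C@H](Cc2ccccc2)COC1=O | intermediate
14 | (R)-4-benzyl-3-butanoyl-1,3-oxazolidin-2-one | CCCC(=O)N1[C@H](Cc2ccccc2)COC1=O | intermediate
15 | sodium Z-enolate of 14 (not isolated) | CC/C=C(\O[Na])N1[C@H](Cc2ccccc2)COC1=O | intermediate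
16 | (R)-4-benzyl-3-[(R)-2-methylbutanoyl]-1,3-oxazolidin-2-one | CC[C@@H](C)C(=O)N1[C@H](Cc2ccccc2)COC1=O | intermediate
17 | (R)-2-methylbutaneperoxoic acid, formed as its lithium salt (not isolated) | CC[C@@H](C)C(=O)OO | intermediate
18 | (R)-2-methylbutanoic acid | CC[C@@H](C)C(=O)O | intermediate
19 | (R)-2-methylbutanoyl chloride | CC[C@@H](C)C(Cl)=O | intermediate
20 | (R)-2-methyl-1-(2,4,6-trihydroxyphenyl)butan-1-one | CC[C@@H](C)C(=O)c1c(O)cc(O)cc1O | intermediate
21 | (R)-2-methyl-1-[2,4,6-trihydroxy-3-(3-methylbut-2-enyl)phenyl]butan-1-one | CC[C@@H](C)C(=O)c1c(O)cc(O)c(CC=C(C)C)c1O | intermediate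
22 | 2-methyl-1-[2,4,6-trihydroxy-3-(1-hydroxy-6-methylheptyl)-5-(3-methylbut-2-enyl)phenyl]propan-1-one, the benzylic carbinol of ring B (racemic, not isolated) | CC(C)C(=O)c1c(O)c(CC=C(C)C)c(O)c(C(O)CCCCC(C)C)c1O | intermediate
23 | 2-methyl-1-[2,4,6-trihydroxy-3-(3-methylbut-2-enyl)-5-[6-methyl-1-(4-methylphenyl)sulfonylheptyl]phenyl]propan-1-one (racemic) | CC(C)C(=O)c1c(O)c(CC=C(C)C)c(O)c(C(CCCCC(C)C)S(=O)(=O)c2ccc(C)cc2)c1O | intermediate
24 | 3,5-dihydroxy-4-(3-methylbut-2-enyl)-6-(6-methylheptylidene)-2-(2-methylpropanoyl)cyclohexa-2,4-dien-1-one, the quinone methide of ring B (alkene geometry not defined, not isolated) | CC(C)CCCCC=C1C(=O)C(C(=O)C(C)C)=C(O)C(CC=C(C)C)=C1O | intermediate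
25 | (2R)-2-methyl-1-[2,4,6-trihydroxy-3-(3-methylbut-2-enyl)-5-[(1R)-6-methyl-1-[2,4,6-trihydroxy-3-(3-methylbut-2-enyl)-5-(2-methylpropanoyl)phenyl]heptyl]phenyl]butan-1-one | CC[C@@H](C)C(=O)c1c(O)c(CC=C(C)C)c(O)c([C@H](CCCCC(C)C)c2c(O)c(CC=C(C)C)c(O)c(C(=O)C(C)C)c2O)c1O | target

## Step count and risks

Total steps: 12. Longest linear sequence: 7 steps (5, 6, 7, 8, 9, 10, 12).

The three steps most likely to fail:

Step 12 (key Michael addition; the face selectivity of the squaramide is not established for this substrate pair). The fallback sets out from 23 and 21 and comes back at 25. The coupling is run without a chiral catalyst (Et3N, CHCl3, 0 °C), which gives 25 together with its bridge epimer (2R)-2-methyl-1-[2,4,6-trihydroxy-3-(3-methylbut-2-enyl)-5-[(1S)-6-methyl-1-[2,4,6-trihydroxy-3-(3-methylbut-2-enyl)-5-(2-methylpropanoyl)phenyl]heptyl]phenyl]butan-1-one F1 in about equal amounts. The two are diastereomers and are separated by preparative HPLC on a cellulose-based chiral stationary phase. Stereocontrol is thus replaced by separation.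

Step 11 (the sulfinate may lose to a second molecule of 10, giving the symmetrical ring B dimer). The fallback sets out from 10 and 5 and comes back at 23. A Mannich (Betti-type) three-component reaction with morpholine in EtOH at rt gives the Mannich base 2-methyl-1-[2,4,6-trihydroxy-3-(3-methylbut-2-enyl)-5-(6-methyl-1-morpholin-4-ylheptyl)phenyl]propan-1-one F2. The aldehyde is tied up by the amine before it meets the arene, and the internally hydrogen-bonded amine is not displaced at rt, so dimer formation is suppressed. F2 is then stirred with p-TolSO2H (2.2 equiv) in CH2Cl2; protonation makes morpholine a leaving group and sulfinate replaces it at the benzylic carbon to give 23.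

Step 9 (partial racemisation of the α-stereocentre, or a poor yield, under AlCl3). The fallback sets out from 18 and 6 and comes back at 20. Acid 18 is converted with carbonyldiimidazole and MeNH(OMe)·HCl into the Weinreb amide (R)-N-methoxy-N,2-dimethylbutanamide F3. Phloroglucinol 6 is protected with MOMCl and iPr2NEt in CH2Cl2 as 1,3,5-tris(methoxymethoxy)benzene F4. Directed ortho-lithiation of F4 (n-BuLi, THF, 0 °C) gives 2,4,6-tris(methoxymethoxy)phenyllithium F5, which adds to F3 at −78 °C to give (R)-2-methyl-1-[2,4,6-tris(methoxymethoxy)phenyl]butan-1-one F6; the stable tetrahedral intermediate prevents both over-addition and enolisation. Removal of the three methoxymethyl groups (3 M HCl, MeOH, rt) gives 20.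

## Further compounds

F1 | step 12 | (2R)-2-methyl-1-[2,4,6-trihydroxy-3-(3-methylbut-2-enyl)-5-[(1S)-6-methyl-1-[2,4,6-trihydroxy-3-(3-methylbut-2-enyl)-5-(2-methylpropanoyl)phenyl]heptyl]phenyl]butan-1-one | CC[C@@H](C)C(=O)c1c(O)c(CC=C(C)C)c(O)c([C@@H](CCCCC(C)C)c2c(O)c(CC=C(C)C)c(O)c(C(=O)C(C)C)c2O)c1O
F2 | step 11 | 2-methyl-1-[2,4,6-trihydroxy-3-(3-methylbut-2-enyl)-5-(6-methyl-1-morpholin-4-ylheptyl)phenyl]propan-1-one | CC(C)C(=O)c1c(O)c(CC=C(C)C)c(O)c(C(CCCCC(C)C)N2CCOCC2)c1O
F3 | step 9 | (R)-N-methoxy-N,2-dimethylbutanamide | CC[C@@H](C)C(=O)N(C)OC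
F4 | step 9 | 1,3,5-tris(methoxymethoxy)benzene | COCOc1cc(OCOC)cc(OCOC)c1
F5 | step 9 | 2,4,6-tris(methoxymethoxy)phenyllithium | [Li]c1c(OCOC)cc(OCOC)cc1OCOC
F6 | step 9 | (R)-2-methyl-1-[2,4,6-tris(methoxymethoxy)phenyl]butan-1-one | CC[C@@H](C)C(=O)c1c(OCOC)cc(OCOC)cc1OCOC
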